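The numbers in the tables stem from a simulated flask on assumed constants; noise was put on by code.

The ratio of target booked to starting material lost elsewhere is the figure we keep for these flasks, so we run a ledger on the starting material, the limiting reagent.

| flask | starting material | free enzyme | temperature | remark | time |
|---|---|---|---|---|---|
| west | 0.012 M | 0.0059 mol% | −20 °C | run made earlier |  |
| north | 0.012 M | 0.0092 mol% | 5 °C | run made earlier |  |
| south | 0.0060 M | 0.0042 mol% | −20 °C | run made earlier |  |
| green | 0.012 M | 0.0042 mol% | 5 °C |  | 20 min |
| violet | 0.012 M | 0.0042 mol% | 25 °C |  | 20 min |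
| teal | 0.012 M | 0.0042 mol% | −15 °C |  | 20 min |

| run | time / min | target / % | starting material / % |
|---|---|---|---|
| west | 10.0 | 50.5 | 37.8 |
| west | 20.0 | 62.7 | 20.6 |
| west | 30.0 | 69.3 | 15.1 |
| west | 50.0 | 73.2 | 9.6 |
| west | 60.0 | 75.4 | 7.1 |
| west | 80.0 | 75.8 | 4.6 |
| north | 1.33 | 30.7 | 57.2 |
| north | 4.00 | 52.9 | 27.7 |
| north | 6.00 | 59.9 | 19.5 |
| north | 10.0 | 66.4 | 12.4 |
| north | 15.0 | 69.3 | 8.6 |
| north | 20.0 | 69.7 | 7.3 |
| north | 25.0 | 72.0 | 5.0 |
| south | 6.00 | 12.8 | 78.7 |
| south | 15.0 | 24.6 | 59.4 |
| south | 20.0 | 30.4 | 52.5 |
| south | 40.0 | 41.2 | 35.5 |
| south | 80.0 | 50.5 | 21.2 |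

(readings scatter by 0.5 percentage points)

- the flask that comes out highest in amount of target, in percent of the starting material charged, or "all alike" when all lie within 1.5 percentage points (green / violet / teal / all alike)
- target at the end, in percent of the starting material charged, green
- target at the end, in percent of the starting material charged, violet
- target at the end, in percent of the starting material charged, teal



Each mole charged is entered as left, as target, or as gap, the part the readings do not show. In the north run at 10.0 min, 12.4% is left and 66.4% is target, so the gap is 21.2%. That gives 3.13, the ledger ratio, target entered per unit of gap. The first north reading gives 2.54, so we take the ratio at this later reading, where the amount left is near what we expect in green.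

Green shares its temperature and starting concentration with north and differs in loading. Holding those two fixed, we assume that the target entry scales with free enzyme and the gap does not. Green's ratio is then 1.43, a selectivity of 58.8%. North's inverse fraction left climbs by 0.706 min⁻¹ above its starting value of one. Splitting that by the ledger and scaling the target part gives 0.415 min⁻¹ for green. After 20 min, green should therefore have 10.7% left and 52.5% as target.

The west run at 20.0 min, at −20 °C, has a ratio of 3.75. Scaled to the loading of teal, which stands at −15 °C, this becomes 2.67, about twice green's. That is a selectivity of 72.8%, but target is that share of what has been consumed, so the consumption has to be entered too. West's inverse fraction left climbs by 0.193 min⁻¹ above its starting value of one. Splitting that by the ledger and scaling the target part gives 0.149 min⁻¹ for teal, with no correction for the difference in temperature between west and teal. After 20 min, teal should therefore have 25.1% left and 54.5% as target, more than green's 52.5%, so we put teal above green by 2 percentage points. Violet, at 25 °C, lies beyond the runs, so we enter no figure for it and leave it unranked.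

The forecast named teal, with 53.5% for green, 44.5% for violet and 56.5% for teal, and held that “Warming therefore favours the side path”.

Teal comes out highest at 55.0%, above green at 51.6%, while violet gives 18.3%. In violet, free enzyme is down to 0.0515% at 10.0 min, and target stands at 18.3% then and 18.3% at 20.0 min.

    starting material + free enzyme → target + free enzyme, rate k1*[starting material]^2*[free enzyme]/(1 + ([starting material]/Kh1)^2) (13.0 mM, k = 7.60 × 10⁵ M⁻² s⁻¹, Ea = 18.0 kJ mol⁻¹)
    free enzyme → unfolded enzyme (k = 2.60 × 10⁻⁴ min⁻¹, Ea = 275 kJ mol⁻¹)
    2 starting material → homo dimer (k = 6.40 M⁻¹ min⁻¹, Ea = 36.0 kJ mol⁻¹)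
    (constants at 5 °C)

The gap is homo dimer, and green holds 51.6% target against 37.4% of it, a ratio of 1.38 beside our 1.43. Scaling 3.13 to the neighbour of green at 0.0071 mol% gives 2.42, and that flask holds 64.6% target against 27.6% homo dimer, a ratio of 2.34.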